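**Retrosynthetic overview**
1. Target 13 ⇒ two chemoselective Mitsunobu esterifications of the diol-phenol core 9 with unprotected acids: (Z)-ferulic acid on the unbranched C9′–OH first, then (E)-p-coumaric acid on the β-branched C9–OH.
2. Core 9 ⇒ reductive opening of the 14-membered macrodilactone 8, in which a threitol acetonide bridges the C3 carboxyl and the C5 propanoyl chain.
3. Macrodilactone 8 ⇒ one oxidative operation on the acyclic mixed diester 5: 8–5′ radical cross-coupling closes the macrolactone and quinone methide trapping closes the dihydrofuran (ring C), setting C2 and C3 together.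
4. Diester 5 ⇒ ferulic acid, dihydroferulic acid and the tartrate-derived diol 2; (Z)-ferulic acid comes from (E)-ferulic acid by photoisomerisation.
5. Ring order: all four benzene rings are bought; macrolactone and ring C form together (step 3); the macrolactone is opened again (step 4).

Numbering used: benzofuran numbering for the core (O1, C2, C3, C3a, C5, C7). C9 is the CH2O on C3 and C9′ is the terminal CH2O of the propyl chain. C8 is the ferulate α-carbon (future C3) and C5′ is the carbon ortho to the phenol of the dihydroferulate ring (future C3a). Ring A is the 2-aryl ring, ring B the benzo ring, ring C the dihydrofuran.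

The enantiomer of diol 2 that favours the (2R,3R)-macrocycle 8 is used as the tether. The sense of induction is not predicted with confidence. The two diastereomeric macrocycles are separable in any case.

**Route**

Step 1
Reactants: 1 (E)-ferulic acid; 2 trans-2,2-dimethyl-1,3-dioxolane-4,5-dimethanol (3 equiv, enantiomer chosen for the (2R,3R)-macrocycle 8)
Product: 3 mono-(E)-ferulate of diol 2
Conditions: PPh3, DIAD, THF, 0 °C to rt
Reagents that add atoms: none
Why: Mitsunobu esterification engages the carboxylic acid (pKa about 4.5) and not the phenol (pKa about 10), so no protecting group is needed, the excess of the C2-symmetric diol gives the mono-ester, and the trans-acetonide disfavours cycloetherification; the stereocenters of 2 are not at the reacting carbons.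

Step 2
Reactants: 3 mono-(E)-ferulate of diol 2; 4 3-(4-hydroxy-3-methoxyphenyl)propanoic acid (dihydroferulic acid)
Product: 5 mixed (E)-ferulate/dihydroferulate diester of diol 2
Conditions: PPh3, DIAD, THF, 0 °C to rt
Reagents that add atoms: none
Why: a second chemoselective Mitsunobu esterification of the remaining primary alcohol with the carboxyl of the phenolic acid; no stereocenter is touched.

Step 3
Reactants: 5 mixed (E)-ferulate/dihydroferulate diester of diol 2
Product: 8 (2R,3R)-trans-dihydrobenzofuran macrodilactone, via bis(phenoxyl) diradical 6 (not isolated), via quinone methide macrocycle 7 (not isolated)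
Conditions: Ag2O (1.3 equiv), CH2Cl2/acetone 2:1, 2 mM, rt, dark, 24 h; chromatographic separation of the diastereomeric macrocycles
Reagents that add atoms: none
Why: Proposed new method: Ag2O removes one electron from each guaiacyl phenol to give diradical 6, whose ferulate C8 radical couples with C5′ of the tethered ring (a meta-bridged 14-membered ring; the 8–O–4′ alternative needs a para-bridged 16-membered cyclophane and 8–8′ coupling is impossible because the second unit has no conjugated side chain), the ring B dienone rearomatises to quinone methide 7, and the new phenol adds to C7 anti to the ester to close ring C, so C3 is set by the face of C8 that the C2-symmetric acetonide exposes and C2 is set trans by the usual anti closure; the closest known reaction types are the Ag2O biomimetic 8–5′ dehydrodimerisation of ferulate esters to trans-dihydrobenzofurans, its chiral-auxiliary variants, and chiral-diol-templated intramolecular oxidative aryl couplings.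

Step 4
Reactants: 8 (2R,3R)-trans-dihydrobenzofuran macrodilactone
Product: 9 (2R,3S)-dihydrodehydrodiconiferyl alcohol
Conditions: i-Bu2AlH (8 equiv), THF/toluene, −78 to 0 °C; MeOH, aq. potassium sodium tartrate (KNaC4H4O6)
Reagents that add atoms: none
Why: DIBAL-H ester reduction converts both lactone carbonyls to primary alcohols under weakly basic conditions that avoid E1cB opening of the 3-acyl dihydrobenzofuran, and releases the water-soluble tether 2; C2 and C3 keep their geometry (3R becomes 3S only through the CIP priority change).

Step 5
Reactants: 1 (E)-ferulic acid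
Product: 10 (Z)-ferulic acid
Conditions: hν 365 nm, degassed MeOH, 5 mM, rt; chromatography in the dark (E-acid recycled)
Reagents that add atoms: none
Why: direct E/Z photoisomerisation of the cinnamate chromophore gives a photostationary mixture from which the Z-acid is separated; no stereocenter is involved.

Step 6
Reactants: 9 (2R,3S)-dihydrodehydrodiconiferyl alcohol; 10 (Z)-ferulic acid (1.05 equiv)
Product: 11 9′-O-[(Z)-feruloyl]-(2R,3S)-dihydrodehydrodiconiferyl alcohol
Conditions: DIAD, then PPh3 added last, THF, −20 to 0 °C, dark
Reagents that add atoms: none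
Why: Mitsunobu esterification is an SN2 displacement at the carbinol carbon, roughly ten times faster at the unbranched 3-arylpropanol than at the β-branched C9 carbinol, and it leaves both phenols alone; C2 and C3 are untouched and the Z-alkene survives at low temperature in the dark with no free phosphine.

Step 7
Reactants: 11 9′-O-[(Z)-feruloyl]-(2R,3S)-dihydrodehydrodiconiferyl alcohol; 12 (E)-p-coumaric acid (1.5 equiv)
Product: 13 CNP0267960.2
Conditions: DIAD, then PPh3 added last, THF, 0 °C to rt, dark
Reagents that add atoms: none
Why: the same chemoselective Mitsunobu esterification now acylates the only remaining aliphatic hydroxyl with the carboxyl of the unprotected acid in preference to the three phenols; C2 and C3 are untouched and both alkene geometries are retained.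

**Compound list**
1 | (E)-ferulic acid | COc1cc(/C=C/C(=O)O)ccc1O | starting material
2 | trans-2,2-dimethyl-1,3-dioxolane-4,5-dimethanol (2,3-O-isopropylidenethreitol; one enantiomer, whose stereocenters the SMILES omit here and in all its esters) | CC1(C)OC(CO)C(CO)O1 | starting material
3 | [trans-5-(hydroxymethyl)-2,2-dimethyl-1,3-dioxolan-4-yl]methyl (E)-3-(4-hydroxy-3-methoxyphenyl)prop-2-enoate | CC1(C)OC(COC(=O)/C=C/c2ccc(O)c(OC)c2)C(CO)O1 | intermediate
4 | 3-(4-hydroxy-3-methoxyphenyl)propanoic acid (dihydroferulic acid) | COc1cc(CCC(=O)O)ccc1O | starting material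
5 | mixed diester of diol 2: one arm (E)-ferulate, other arm 3-(4-hydroxy-3-methoxyphenyl)propanoate | CC1(C)OC(COC(=O)/C=C/c2ccc(O)c(OC)c2)C(COC(=O)CCc2ccc(O)c(OC)c2)O1 | intermediate
6 | bis(phenoxyl) diradical of 5 (not isolated) | CC1(C)OC(COC(=O)/C=C/c2ccc([O])c(OC)c2)C(COC(=O)CCc2ccc([O])c(OC)c2)O1 | intermediate
7 | 8–5′-coupled p-quinone methide macrocycle, (8S), ring B rearomatised, exocyclic alkene geometry not defined (not isolated) | O=C1CCc2cc(OC)c(O)c(c2)[C@@H](C(=O)OCC2OC(C)(C)OC2CO1)C=C1C=CC(=O)C(OC)=C1 | intermediate
8 | 14-membered macrodilactone: (2R,3R)-trans-2-(4-hydroxy-3-methoxyphenyl)-7-methoxy-2,3-dihydrobenzofuran whose C3 carboxyl and C5 propanoyl group are esterified to the two CH2O arms of the trans-acetonide | O=C1CCc2cc(OC)c3c(c2)[C@@H](C(=O)OCC2OC(C)(C)OC2CO1)[C@H](c2ccc(O)c(OC)c2)O3 | intermediate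
9 | (2R,3S)-2-(4-hydroxy-3-methoxyphenyl)-3-(hydroxymethyl)-5-(3-hydroxypropyl)-7-methoxy-2,3-dihydrobenzofuran (dihydrodehydrodiconiferyl alcohol) | OCCCc1cc(OC)c2c(c1)[C@@H](CO)[C@H](c1ccc(O)c(OC)c1)O2 | intermediate
10 | (Z)-ferulic acid | COc1cc(/C=C\C(=O)O)ccc1O | intermediate
11 | 9′-O-[(Z)-feruloyl]-(2R,3S)-dihydrodehydrodiconiferyl alcohol (free C9–OH) | COc1cc(/C=C\C(=O)OCCCc2cc(OC)c3c(c2)[C@@H](CO)[C@H](c2ccc(O)c(OC)c2)O3)ccc1O | intermediate
12 | (E)-p-coumaric acid | O=C(O)/C=C/c1ccc(O)cc1 | starting material
13 | CNP0267960.2: (2R,3S)-core with 9-O-(E)-p-coumaroyl and 9′-O-(Z)-feruloyl esters | COc1cc(/C=C\C(=O)OCCCc2cc(OC)c3c(c2)[C@@H](COC(=O)/C=C/c2ccc(O)cc2)[C@H](c2ccc(O)c(OC)c2)O3)ccc1O | target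

**Step count**
Total: 7 steps. Longest linear sequence: 6 steps (1, 2, 3, 4, 6, 7); step 5 is a one-step side branch.

**Three steps most likely to fail**

Step 3 (templated oxidative macro-bicyclisation). The risks are oligomerisation, 8–O–4′ coupling, and low diastereoselectivity. The fallback sets out from compound 3 and gives up the template. Classical intermolecular Ag2O dehydrodimerisation of 3 (0.1 M, CH2Cl2/acetone) gives the 8–5′ dehydrodiferulate bis(threitol acetonide) ester F1. Its (2R,3R) diastereomer is separated by preparative HPLC, the two auxiliaries serving as resolving handles. Hydrogenation of the cinnamate alkene (H2, Pd/C, EtOAc, 1 atm) gives the dihydro diester F2. i-Bu2AlH then cleaves both auxiliaries, and the route is rejoined at compound 9.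

Step 6 (regioselective Mitsunobu with the light- and phosphine-sensitive Z-acid). The risks are Z to E isomerisation and incomplete discrimination of the two primary alcohols. The fallback sets out from compound 9 and uses compound 1 instead of 10. Mitsunobu esterification at −40 °C with the robust (E)-acid gives the 9′-O-(E)-feruloyl ester F3. Irradiation of F3 at 365 nm in MeOH, with chromatographic isolation of the Z-isomer in the dark and re-irradiation of recovered E-ester, rejoins the route at compound 11. Step 5 is then not needed.

Step 7 (Mitsunobu at the β-branched C9–OH with the Z-ester already in place). The risks are sluggish displacement and erosion of the Z-geometry. The fallback sets out from compound 9 and puts the Z-ester on last.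
- Immobilised Candida antarctica lipase B (Novozym 435) with vinyl acetate in MTBE acetylates only the unbranched hydroxyl, giving the 9′-O-acetate F4.
- Mitsunobu esterification with acid 12 at C9–OH, which can now be forced, gives the 9′-O-acetyl-9-O-(E)-p-coumaroyl ester F5.
- The same lipase with n-butanol in MTBE removes only the acetate, giving the 9-O-(E)-p-coumaroyl diol F6.
- A final cold Mitsunobu esterification of the one free, unbranched alcohol with acid 10 rejoins the route at compound 13, bypassing 11.

**Further compounds**
F1 | step 3 | bis{[trans-5-(hydroxymethyl)-2,2-dimethyl-1,3-dioxolan-4-yl]methyl} ester of (2R,3R)-trans-8–5′-dehydrodiferulic acid (C3 carboxylate and C5 (E)-acrylate) | OCC1OC(C)(C)OC1COC(=O)/C=C/c1cc(OC)c2c(c1)[C@@H](C(=O)OCC1OC(C)(C)OC1CO)[C@H](c1ccc(O)c(OC)c1)O2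
F2 | step 3 | side-chain dihydro derivative of F1 (C3 carboxylate and C5 propanoate), (2R,3R) | OCC1OC(C)(C)OC1COC(=O)CCc1cc(OC)c2c(c1)[C@@H](C(=O)OCC1OC(C)(C)OC1CO)[C@H](c1ccc(O)c(OC)c1)O2
F3 | step 6 | 9′-O-[(E)-feruloyl]-(2R,3S)-dihydrodehydrodiconiferyl alcohol | COc1cc(/C=C/C(=O)OCCCc2cc(OC)c3c(c2)[C@@H](CO)[C@H](c2ccc(O)c(OC)c2)O3)ccc1O
F4 | step 7 | 9′-O-acetyl-(2R,3S)-dihydrodehydrodiconiferyl alcohol | CC(=O)OCCCc1cc(OC)c2c(c1)[C@@H](CO)[C@H](c1ccc(O)c(OC)c1)O2
F5 | step 7 | 9′-O-acetyl-9-O-[(E)-p-coumaroyl]-(2R,3S)-dihydrodehydrodiconiferyl alcohol | CC(=O)OCCCc1cc(OC)c2c(c1)[C@@H](COC(=O)/C=C/c1ccc(O)cc1)[C@H](c1ccc(O)c(OC)c1)O2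
F6 | step 7 | 9-O-[(E)-p-coumaroyl]-(2R,3S)-dihydrodehydrodiconiferyl alcohol | OCCCc1cc(OC)c2c(c1)[C@@H](COC(=O)/C=C/c1ccc(O)cc1)[C@H](c1ccc(O)c(OC)c1)O2
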